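| setting | grey | green | flask |
|---|---|---|---|
| D | 0.13 M | 0.13 M | 0.13 M |
| J | 2 equiv | 2 equiv | 2.00 equiv |
| G | 0.039 M | 0.039 M | 0.0390 M |
| L | 5 mol% | 3.4 mol% | 5 mol% |
| remark | the very flask that is asked about, followed so far | run made earlier |  |

| run | time / h | E / % | D / % |
|---|---|---|---|
| grey | 0.667 | 1.7 | 90.1 |
| grey | 1.00 | 3.2 | 85.1 |
| grey | 1.33 | 3.1 | 79.7 |
| grey | 2.00 | 7.1 | 73.6 |
| grey | 3.00 | 15.1 | 65.4 |
| grey | 5.00 | 25.4 | 50.5 |
| grey | 8.00 | 39.0 | 37.6 |
| green | 0.833 | 0.8 | 91.6 |
| green | 2.50 | 6.2 | 78.3 |
| green | 4.00 | 11.2 | 66.4 |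
| green | 6.00 | 18.2 | 58.4 |
| green | 10.0 | 30.5 | 46.1 |
| green | 12.0 | 35.0 | 42.3 |
| green | 15.0 | 39.7 | 37.5 |

(scatter of a reading: 1 percentage point)

- the analysis behind the earlier runs scatters by 1 percentage point, standard deviation

- apparent order in L when 30 % of the D are converted (percent change of the rate of making E for one percent more L charged)

**The leftover.** At 8.00 h the grey flask holds 23.4 % of the D charged as neither D nor E, and I follow the rate of making E, not the loss of D.

**Time ladder.** In the grey flask the gap comes first, standing at 19.3 % by 2.00 h. Next comes the look itself, which I interpolate at 2.44 h, later than that. Last comes a fading: the fractional loss of D sags from 0.156 h⁻¹ to 0.0983 h⁻¹, which reads as a time of about 13.3 h, far later than the look.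

**Reading order.** The apparent order is the logarithm of the rate ratio divided by the lever, the natural logarithm of the ratio of the two loadings 0.386. E gained over windows centred at equal D, grey from 1.00 h to 5.00 h and green from 2.50 h to 6.00 h, gives a ratio of 1.62, so I commit to 1.25. The scatter puts 13.4 % on that ratio, and dividing by the lever makes this 0.347 in the order.

**The forecast.** It says 1.4, between 0.95 and 1.85, higher than mine, noting “Scatter makes the slopes uncertain by about 10% each”.

**The flask.** It gives 1.2. At 3.35 h X is made 1.27 times as fast as it is used up, each step taken net.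

    D + L → L + X (k = 0.420 L mol⁻¹ min⁻¹)
    J + L + X → L + E (k = 4.60 L² mol⁻² min⁻¹)
    J + G → Q (k = 0.380 L mol⁻¹ min⁻¹)
    L → Z (k = 0.00130 min⁻¹)

Times the lever, the forecast's distance from this is 7.60 % on the rate ratio, less than the 13.4 % of the readings. In the simulated flask with twice the L the lever is 0.693, and the rate factor of 2.20 there gives an order of 1.14.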